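**Retrosynthetic overview**
1. The target is a 7-hydroxy-5-methylchromone (rings A/C) whose C-2 is bonded to C-1′ of a resorcinol ring B (OH at C-2′ and C-4′). The ortho carbon C-6′ of ring B carries the CH2 that sits on C-6 of a 4-hydroxy-2-pyranone (ring D).
2. Key disconnection: both bonds that tie ring B to the rest (C-1′–C-2 of the chromone and C-6′–CH2) are cut together. Ring B leaves as 3,5-dimethoxybenzyne, and the precursor is the dihetarylmethane chromone–CH2–pyranone, whose C-2–CH2 σ-bond takes up the aryne (a vinylogous aryne acyl-alkylation).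
3. The dihetarylmethane comes from addition–elimination of the lithiated 6-methyl group of O-benzyl triacetic acid lactone at C-2 of a 2-(methylsulfonyl)chromone.
4. Ring order: rings A, B and D are bought (orcacetophenone, 3,5-dimethoxyphenol, triacetic acid lactone). Ring C is closed first by CS2 annulation (step 2), ring B is then inserted between rings C and D (step 8), and global O-dealkylation ends the route.

Key step: step 8

Assumption: the target has no stereocentre, and the C-2–C-1′ axis (one ring without ortho substituents at the axis) is not configurationally stable, so the compound is achiral and the route needs no stereocontrol.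

**Step 1**
Reactants: 1 4-hydroxy-6-methyl-2H-pyran-2-one (triacetic acid lactone)
Product: 2 4-(benzyloxy)-6-methyl-2H-pyran-2-one
Conditions: BnBr, K2CO3, DMF, rt to 50 °C
Reagents that add atoms: benzyl bromide, BrCc1ccccc1
Why: Williamson-type O-alkylation of the vinylogous acid should occur mainly at the 4-oxygen of the ambident anion in a polar aprotic solvent, and the minor C-3 and 2-O benzyl isomers should be removable by crystallisation.

**Step 2**
Reactants: 3 1-(2,4-dihydroxy-6-methylphenyl)ethan-1-one
Product: 4 4,7-dihydroxy-5-methyl-2H-chromene-2-thione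
Conditions: KOtBu (4.5 equiv), CS2, THF, 0 °C to rt; then aq. HCl
Reagents that add atoms: carbon disulfide, S=C=S
Why: The ketone enolate should add to CS2 and the ortho-phenoxide should close onto the dithiocarboxylate with loss of hydrosulfide (Claisen-type thioacylation and cyclocondensation, the usual entry from 2-hydroxyacetophenones to 4-hydroxy-2-thiocoumarins), which forms ring C.

**Step 3**
Reactants: 4 4,7-dihydroxy-5-methyl-2H-chromene-2-thione
Product: 5 7-methoxy-5-methyl-2-(methylsulfanyl)-4H-chromen-4-one
Conditions: MeI (2.5 equiv), K2CO3, acetone, reflux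
Reagents that add atoms: iodomethane, CI
Why: Alkylation of the ambident thione anion should take place at the soft sulfur to give the 2-alkylthio-4-chromenone tautomer, and the free 7-phenol should be methylated in the same pot (Williamson ether synthesis).

**Step 4**
Reactants: 5 7-methoxy-5-methyl-2-(methylsulfanyl)-4H-chromen-4-one
Product: 6 7-methoxy-5-methyl-2-(methylsulfonyl)-4H-chromen-4-one
Conditions: mCPBA (2.3 equiv), CH2Cl2, 0 °C to rt
Reagents that add atoms: mCPBA, OOC(=O)c1cccc(Cl)c1
Why: Peracid oxidation of the sulfide to the sulfone should be clean because the electron-poor C-2=C-3 bond of the chromone is not epoxidised by mCPBA.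

**Step 5**
Reactants: 2 4-(benzyloxy)-6-methyl-2H-pyran-2-one (2.1 equiv); 6 7-methoxy-5-methyl-2-(methylsulfonyl)-4H-chromen-4-one
Product: 8 2-{[4-(benzyloxy)-2-oxo-2H-pyran-6-yl]methyl}-7-methoxy-5-methyl-4H-chromen-4-one, via lithiated pyranone 7 (not isolated)
Conditions: 2, LDA, THF, −78 °C; then 6, −78 to −30 °C; aq. NH4Cl
Reagents that add atoms: none
Why: LDA should deprotonate the 6-methyl group to the extended dienolate 7, which should add through its exocyclic carbon to C-2 of the sulfonylchromone and expel methanesulfinate (addition–elimination, nucleophilic vinylic substitution, as known for 2-sulfinyl- and 2-sulfonylchromones), while the second equivalent of 7 takes up the acidic methylene proton of 8 and is recovered as 2.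

**Step 6**
Reactants: 9 3,5-dimethoxyphenol
Product: 10 2-bromo-3,5-dimethoxyphenol
Conditions: NBS (1.0 equiv), CH2Cl2, −78 to 0 °C
Reagents that add atoms: N-bromosuccinimide, O=C1CCC(=O)N1Br
Why: Electrophilic aromatic bromination at low temperature should favour C-2 (ortho to OH, para to OMe, two equivalent sites) over C-4, which is flanked by two methoxy groups.

**Step 7**
Reactants: 10 2-bromo-3,5-dimethoxyphenol
Product: 13 3,5-dimethoxy-2-(trimethylsilyl)phenyl trifluoromethanesulfonate, via aryl silyl ether 11 (not isolated), via lithium silylphenolate 12 (not isolated)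
Conditions: HMDS, THF, 70 °C, then evaporation; n-BuLi, THF, −78 °C; Tf2O, −78 to 0 °C
Reagents that add atoms: hexamethyldisilazane, C[Si](C)(C)N[Si](C)(C)C; triflic anhydride, O=S(=O)(OS(=O)(=O)C(F)(F)F)C(F)(F)F
Why: O-silylation, bromine–lithium exchange and 1,3-O-to-C silyl shift (retro-Brook rearrangement) should give the ortho-silyl phenolate, which is triflated in the same pot, the standard way from ortho-bromophenols to ortho-silylaryl triflate aryne precursors.

**Step 8**
Reactants: 8 2-{[4-(benzyloxy)-2-oxo-2H-pyran-6-yl]methyl}-7-methoxy-5-methyl-4H-chromen-4-one; 13 3,5-dimethoxy-2-(trimethylsilyl)phenyl trifluoromethanesulfonate (1.3 equiv)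
Product: 16 2-{2-[(4-benzyloxy-2-oxo-2H-pyran-6-yl)methyl]-4,6-dimethoxyphenyl}-7-methoxy-5-methyl-4H-chromen-4-one, via 3,5-dimethoxybenzyne 14 (not isolated), via spirocyclobutene enolate 15 (not isolated)
Conditions: CsF (3 equiv), MeCN, 60 °C, slow addition of 13
Reagents that add atoms: none
Why: Proposed new method: fluoride converts 13 into 3,5-dimethoxybenzyne 14 and holds 8 as the caesium carbanion of its doubly vinylogous methylene; the carbanion adds to the aryne carbon remote from the 3-methoxy group, the resulting aryl anion (ortho to OMe) adds to chromone C-2, the vinylogous acyl carbon on the same methine, to give the spiro-benzocyclobutene enolate 15, and strain-driven retro-Michael cleavage of the C-2–CH bond restores the chromone and leaves a benzylic, pyranone-stabilised carbanion that is protonated by further 8. The closest known reaction type is the insertion of arynes into the C–C σ-bond of β-ketoesters, β-diketones and malonates (aryne acyl-alkylation), in which a ketone or ester carbonyl carbon plays the part taken here by C-2 of the chromone (a β-alkoxy enone), so this is its vinylogous version. No ring of the target is closed: the only closure is the transient four-membered ring of 15, formed by a 4-exo-trig conjugate addition and opened again in the fragmentation. No stereocentre remains, since the two of 15 are lost on ring opening. Three selectivities are needed: the aryne regiochemistry (chromone ortho to OMe, CH2 meta), secured by the distortion of the 3-alkoxyaryne as in known acyl-alkylations of such arynes; closure onto chromone C-2 and not onto pyranone C-6, secured by the ketone-level enone of the chromone being more electrophilic than the lactone-level, 4-alkoxy-deactivated dienoate (both carbonyl carbons are out of reach, since their attack would lock an anti-periplanar four-atom unit into a six-membered ring); and carbanion capture of the aryne over [4+2] addition across the 2-pyranone, secured by keeping 8 deprotonated and adding 13 slowly.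

**Step 9**
Reactants: 16 2-{2-[(4-benzyloxy-2-oxo-2H-pyran-6-yl)methyl]-4,6-dimethoxyphenyl}-7-methoxy-5-methyl-4H-chromen-4-one
Product: 17 2-{2,4-dihydroxy-6-[(4-hydroxy-2-oxo-2H-pyran-6-yl)methyl]phenyl}-7-hydroxy-5-methyl-4H-chromen-4-one (CNP0309284.0)
Conditions: BBr3 (10 equiv), pentamethylbenzene, CH2Cl2, −78 °C to rt; then MeOH, H2O
Reagents that add atoms: none
Why: Lewis-acid ether cleavage with BBr3 should remove the three aryl methyl ethers by bromide attack on the boron-complexed ethers and the vinylogous benzyl ester by ionisation to a benzyl cation that pentamethylbenzene traps, while the chromone and the 4-hydroxy-2-pyranone are stable to the reagent.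

**Compound list**
1 | 4-hydroxy-6-methyl-2H-pyran-2-one | Cc1cc(O)cc(=O)o1 | starting material
2 | 4-(benzyloxy)-6-methyl-2H-pyran-2-one | Cc1cc(OCc2ccccc2)cc(=O)o1 | intermediate
3 | 1-(2,4-dihydroxy-6-methylphenyl)ethan-1-one | CC(=O)c1c(C)cc(O)cc1O | starting material
4 | 4,7-dihydroxy-5-methyl-2H-chromene-2-thione | Cc1cc(O)cc2oc(=S)cc(O)c12 | intermediate
5 | 7-methoxy-5-methyl-2-(methylsulfanyl)-4H-chromen-4-one | COc1cc(C)c2c(c1)oc(SC)cc2=O | intermediate
6 | 7-methoxy-5-methyl-2-(methylsulfonyl)-4H-chromen-4-one | COc1cc(C)c2c(c1)oc(S(C)(=O)=O)cc2=O | intermediate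
7 | lithium [4-(benzyloxy)-2-oxo-2H-pyran-6-yl]methanide (lithiated pyranone) | [Li]Cc1cc(OCc2ccccc2)cc(=O)o1 | intermediate
8 | 2-{[4-(benzyloxy)-2-oxo-2H-pyran-6-yl]methyl}-7-methoxy-5-methyl-4H-chromen-4-one | COc1cc(C)c2c(c1)oc(Cc1cc(OCc3ccccc3)cc(=O)o1)cc2=O | intermediate
9 | 3,5-dimethoxyphenol | COc1cc(O)cc(OC)c1 | starting material
10 | 2-bromo-3,5-dimethoxyphenol | COc1cc(O)c(Br)c(OC)c1 | intermediate
11 | (2-bromo-3,5-dimethoxyphenoxy)trimethylsilane | COc1cc(O[Si](C)(C)C)c(Br)c(OC)c1 | intermediate
12 | lithium 3,5-dimethoxy-2-(trimethylsilyl)phenolate | COc1cc([O-])c([Si](C)(C)C)c(OC)c1.[Li+] | intermediate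
13 | 3,5-dimethoxy-2-(trimethylsilyl)phenyl trifluoromethanesulfonate | COc1cc(OS(=O)(=O)C(F)(F)F)c([Si](C)(C)C)c(OC)c1 | intermediate
14 | 3,5-dimethoxybenzyne | COC1=CC(OC)=CC#C1 | intermediate
15 | caesium enolate of the spiro[benzocyclobutene-1,2′-chroman]-4′-one adduct (4-exo adduct at chromone C-2) | COc1cc(C)c2c(c1)OC3(C=C2[O-])c4c(OC)cc(OC)cc4C3c5cc(OCc6ccccc6)cc(=O)o5.[Cs+] | intermediate
16 | 2-{2-[(4-benzyloxy-2-oxo-2H-pyran-6-yl)methyl]-4,6-dimethoxyphenyl}-7-methoxy-5-methyl-4H-chromen-4-one | COc1cc(C)c2c(c1)oc(-c1c(OC)cc(OC)cc1Cc1cc(OCc3ccccc3)cc(=O)o1)cc2=O | intermediate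
17 | 2-{2,4-dihydroxy-6-[(4-hydroxy-2-oxo-2H-pyran-6-yl)methyl]phenyl}-7-hydroxy-5-methyl-4H-chromen-4-one | Cc1cc(O)cc2oc(-c3c(O)cc(O)cc3Cc3cc(O)cc(=O)o3)cc(=O)c12 | target

**Step count and risk**
Total step count: 9. Longest linear sequence: 6 steps (steps 2, 3, 4, 5, 8, 9, from acetophenone 3).

Steps most likely to fail:

1. Step 8 (proposed new method). The aryne may be consumed by [4+2] addition across the pyranone diene. The aryl anion may be protonated before it closes onto C-2, which gives plain C-arylation of the methylene. It may also close onto pyranone C-6 and so give the regioisomeric insertion. The fallback uses known reactions, sets out from 2 and 5 and comes back at 16. Lithiated pyranone 7 (from 2 with LDA, THF, −78 °C) would be alkylated with commercial 2-bromo-3,5-dimethoxybenzyl bromide to give 4-(benzyloxy)-6-(2-bromo-3,5-dimethoxybenzyl)-2H-pyran-2-one F1. Palladium-catalysed Miyaura-type borylation (B2(OH)4, XPhos-Pd precatalyst, KOAc, EtOH, 80 °C) would give {2-[(4-benzyloxy-2-oxo-2H-pyran-6-yl)methyl]-4,6-dimethoxyphenyl}boronic acid F2. Liebeskind–Srogl coupling of F2 with the 2-(methylsulfanyl)chromone 5 (Pd2(dba)3, tri(2-furyl)phosphine, CuTC, THF, 50 °C) would give 16, which goes on to step 9.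

2. Step 5. The base may deprotonate C-3 of the pyranone in place of the 6-methyl group, and the hard lithium dienolate may attack the chromone carbonyl or open the pyranone ring of the chromone instead of substituting at C-2. The fallback replaces the polar addition–elimination by a cross-coupling, sets out from 2 and 5 and comes back at 8. Lithiated pyranone 7 would be quenched with Bu3SnCl to give 4-(benzyloxy)-6-[(tributylstannyl)methyl]-2H-pyran-2-one F3. Palladium-catalysed, copper(I)-carboxylate-mediated coupling of the stannane F3 with thioether 5 (Pd(PPh3)4, CuTC, THF, 50 °C; Liebeskind–Srogl coupling in its organostannane form) would give 8.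

3. Step 9. The liberated benzyl cation may C-benzylate the electron-rich resorcinol ring or C-3 of the pyranone, and the hindered 2′-methyl ether may be cleaved incompletely under conditions that the doubly activated methylene tolerates. The fallback is a staged deprotection that generates no benzyl cation and no Lewis acid complex, sets out from 16 and comes back at 17. Hydrogenolysis of the vinylogous benzyl ester (H2 1 atm, Pd/C, EtOAc, rt, stopped at uptake of one equivalent) would give 2-{2-[(4-hydroxy-2-oxo-2H-pyran-6-yl)methyl]-4,6-dimethoxyphenyl}-7-methoxy-5-methyl-4H-chromen-4-one F4. Nucleophilic demethylation of F4 with sodium ethanethiolate (DMF, 110 °C; SN2 at the methyl groups, the pyranone and the phenols being protected as their anions) would give 17 after acidification.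

**Further compounds**
F1 | step 8 | 4-(benzyloxy)-6-(2-bromo-3,5-dimethoxybenzyl)-2H-pyran-2-one | COc1cc(OC)c(Br)c(Cc2cc(OCc3ccccc3)cc(=O)o2)c1
F2 | step 8 | {2-[(4-benzyloxy-2-oxo-2H-pyran-6-yl)methyl]-4,6-dimethoxyphenyl}boronic acid | COc1cc(OC)c(B(O)O)c(Cc2cc(OCc3ccccc3)cc(=O)o2)c1
F3 | step 5 | 4-(benzyloxy)-6-[(tributylstannyl)methyl]-2H-pyran-2-one | CCCC[Sn](CCCC)(CCCC)Cc1cc(OCc2ccccc2)cc(=O)o1
F4 | step 9 | 2-{2-[(4-hydroxy-2-oxo-2H-pyran-6-yl)methyl]-4,6-dimethoxyphenyl}-7-methoxy-5-methyl-4H-chromen-4-one | COc1cc(C)c2c(c1)oc(-c1c(OC)cc(OC)cc1Cc1cc(O)cc(=O)o1)cc2=O
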